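**Retrosynthetic overview**
- The phenol ring is made last: a gold-catalysed furan–yne cycloisomerisation dearomatises a 2,4-disubstituted furan and forms C4a–C8a and C7–C8, with the oxygen delivered to C8.
- C1/C2: Marshall propargylation of a β-furyl aldehyde with a (R)-butynyl mesylate, then Mitsunobu inversion that installs the C2 acetate.
- C4: iminium-catalysed conjugate addition of a furyl trifluoroborate to a γ-chiral enal.
- C11 and the side chain come from (S)-citronellal (one-carbon degradation, Wittig); the furan comes from furan-3-ylmethanol (acetylation, Ir borylation).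
- Ring order: no ring is closed before the end; the saturated ring and the benzene ring form together in the final step.

Assumption: the SMILES is read as (1S,2S,4S,11S)-2,19-diacetoxyserrulat-14-en-8-ol (serrulatane labels C1, C2, C4, C8, C11 are used below); furan-3-ylmethanol, (S)-citronellal and (R)-but-3-yn-2-ol are bought.

**Step 1**
Reactants: 1 furan-3-ylmethanol
Product: 2 furan-3-ylmethyl acetate
Conditions: Ac2O, pyridine, DMAP (cat.), CH2Cl2, 0 °C → rt
Reagents that add atoms: acetic anhydride CC(=O)OC(C)=O
Why: O-acylation puts the primary acetate of the target in place at the outset, so it never has to be told apart from the phenol later.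

**Step 2**
Reactants: 2 furan-3-ylmethyl acetate
Product: 4 potassium [4-(acetoxymethyl)furan-2-yl]trifluoroborate, via pinacol boronate 3 (not isolated)
Conditions: [Ir(OMe)(cod)]2 (1.5 mol%), dtbpy (3 mol%), B2pin2 (0.55 equiv), hexane, rt; then aq. KHF2, MeOH, rt
Reagents that add atoms: bis(pinacolato)diboron CC1(C)OB(OC1(C)C)B1OC(C)(C)C(C)(C)O1; potassium hydrogen difluoride F.[F-].[K+]
Why: Ir-catalysed C–H borylation is sterically controlled and takes the furan α-position remote from the CH2OAc group, and KHF2 then gives the crystalline trifluoroborate in the same pot.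

**Step 3**
Reactants: 5 (3S)-3,7-dimethyloct-6-enal ((S)-citronellal)
Product: 7 (2S)-2,6-dimethylhept-5-enal, via morpholine enamine 6 (not isolated)
Conditions: morpholine (1.0 equiv), 4 Å MS, toluene, rt, filter, evaporate; then CuCl (10 mol%), O2 (1 atm), MeCN, 0 °C → rt
Reagents that add atoms: morpholine C1COCCN1 (stays only in 6); dioxygen O=O
Why: copper-catalysed aerobic cleavage of the enamine C=C (enamine oxygenation, dioxetane fragmentation) removes C1 of citronellal as a formamide with no free base present, so the new α-stereocentre (future C11, S) is kept and the trisubstituted alkene is untouched.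

**Step 4**
Reactants: 7 (2S)-2,6-dimethylhept-5-enal
Product: 8 (2E,4S)-4,8-dimethylnona-2,7-dienal
Conditions: Ph3P=CHCHO (1.2 equiv), toluene, 80 °C
Reagents that add atoms: (triphenylphosphoranylidene)acetaldehyde O=CC=P(c1ccccc1)(c1ccccc1)c1ccccc1
Why: Wittig olefination with the stabilised formylmethylene ylide is E-selective and not basic enough to epimerise the α-stereocentre.

**Step 5**
Reactants: 4 potassium [4-(acetoxymethyl)furan-2-yl]trifluoroborate + 8 (2E,4S)-4,8-dimethylnona-2,7-dienal
Product: 9 {5-[(3S,4S)-4,8-dimethyl-1-oxonon-7-en-3-yl]furan-3-yl}methyl acetate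
Conditions: (2S,5S)-5-benzyl-2-tert-butyl-3-methylimidazolidin-4-one·HCl (20 mol%), HF (1.0 equiv, 48% aq.), DME, −20 °C
Reagents that add atoms: none
Why: MacMillan iminium-catalysed Friedel–Crafts-type conjugate addition of a heteroaryl trifluoroborate (ipso attack at the C–B carbon) in which the (E)-iminium of 8 is attacked on the face away from the catalyst benzyl group, the sense that gives (R)-adducts from crotonaldehyde and gives 3S here (future C4) because the branched C4 substituent outranks CH2CHO, with catalyst control overriding the resident centre.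

**Step 6**
Reactants: 10 (2R)-but-3-yn-2-ol
Product: 11 (2R)-but-3-yn-2-yl methanesulfonate
Conditions: MsCl, Et3N, CH2Cl2, −78 → 0 °C
Reagents that add atoms: methanesulfonyl chloride CS(=O)(=O)Cl
Why: O-sulfonylation with retention at carbon gives the propargylic electrophile for the Marshall reaction.

**Step 7**
Reactants: 9 {5-[(3S,4S)-4,8-dimethyl-1-oxonon-7-en-3-yl]furan-3-yl}methyl acetate + 11 (2R)-but-3-yn-2-yl methanesulfonate
Product: 13 {5-[(3S,4R,6S,7S)-4-hydroxy-3,7,11-trimethyldodec-10-en-1-yn-6-yl]furan-3-yl}methyl acetate, via allenylzinc reagent 12 (not isolated)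
Conditions: 11 (1.5 equiv), Pd(OAc)2 (5 mol%), PPh3 (5 mol%), Et2Zn (3 equiv), THF, −78 → −20 °C; aq. NH4Cl
Reagents that add atoms: diethylzinc CC[Zn]CC (stays only in 12)
Why: Marshall–Tamaru propargylation in which Pd(0) ionises 11 by anti-SN2', Et2Zn transmetalates to allenylzinc 12, and its closed SE2' transition state adds to the aldehyde with net inversion at the propargylic carbon (3S, future C1) and an anti relationship (4R) under reagent control, the minor syn isomer being removed by chromatography.

**Step 8**
Reactants: 13 {5-[(3S,4R,6S,7S)-4-hydroxy-3,7,11-trimethyldodec-10-en-1-yn-6-yl]furan-3-yl}methyl acetate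
Product: 14 {5-[(3S,4S,6S,7S)-4-acetoxy-3,7,11-trimethyldodec-10-en-1-yn-6-yl]furan-3-yl}methyl acetate
Conditions: PPh3, DIAD, AcOH, toluene, 0 °C → rt
Reagents that add atoms: acetic acid CC(=O)O
Why: Mitsunobu esterification in which acetate displaces the phosphonium-activated oxygen by SN2, inverting 4R to 4S (future C2) and installing the second acetate in the same operation.

**Step 9**
Reactants: 14 {5-[(3S,4S,6S,7S)-4-acetoxy-3,7,11-trimethyldodec-10-en-1-yn-6-yl]furan-3-yl}methyl acetate
Product: 16 [(5S,6S,8S)-6-acetoxy-4-hydroxy-5-methyl-8-[(2S)-6-methylhept-5-en-2-yl]-5,6,7,8-tetrahydronaphthalen-2-yl]methyl acetate (target), via oxepine tautomer 15 (not isolated)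
Conditions: AuCl3 (5 mol%), MeCN (0.05 M), rt, N2
Reagents that add atoms: none
Why: Proposed new method: an all-carbon, four-atom-tether version of the Hashmi gold-catalysed furan–yne phenol synthesis (closest known: AuCl3-catalysed conversion of ω-alkynylfurans into isoindolin-4-ols, isochroman-8-ols and tetrahydroisoquinolin-8-ols), in which π-activation of the alkyne, 6-exo attack by the furan C2=C3 bond to a cyclopropyl gold carbenoid, furan ring-opening to a carbonyl-conjugated carbene and re-closure give oxepine 15 (in equilibrium with the 7,8-arene oxide), which opens with oxygen on the former alkyne terminus, so the OH ends at C8 next to the new ring fusion, the furan 4-substituent becomes the C6 CH2OAc group, and no stereocentre is touched.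

**Compound list**
1 | furan-3-ylmethanol | OCc1ccoc1 | starting material
2 | furan-3-ylmethyl acetate | CC(=O)OCc1ccoc1 | intermediate
3 | [5-(4,4,5,5-tetramethyl-1,3,2-dioxaborolan-2-yl)furan-3-yl]methyl acetate | CC(=O)OCc1coc(c1)B1OC(C)(C)C(C)(C)O1 | intermediate
4 | potassium [4-(acetoxymethyl)furan-2-yl]trifluoroborate | CC(=O)OCc1coc(c1)[B-](F)(F)F.[K+] | intermediate
5 | (3S)-3,7-dimethyloct-6-enal, (S)-citronellal | O=CC[C@@H](C)CCC=C(C)C | starting material
6 | 4-[(1E,3S)-3,7-dimethylocta-1,6-dien-1-yl]morpholine | O1CCN(CC1)/C=C/[C@@H](C)CCC=C(C)C | intermediate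
7 | (2S)-2,6-dimethylhept-5-enal | O=C[C@@H](C)CCC=C(C)C | intermediate
8 | (2E,4S)-4,8-dimethylnona-2,7-dienal | O=C/C=C/[C@@H](C)CCC=C(C)C | intermediate
9 | {5-[(3S,4S)-4,8-dimethyl-1-oxonon-7-en-3-yl]furan-3-yl}methyl acetate | CC(=O)OCc1coc(c1)[C@H]([C@@H](C)CCC=C(C)C)CC=O | intermediate
10 | (2R)-but-3-yn-2-ol | C[C@@H](O)C#C | starting material
11 | (2R)-but-3-yn-2-yl methanesulfonate | C[C@@H](OS(C)(=O)=O)C#C | intermediate
12 | (P)-buta-1,2-dien-1-yl(ethyl)zinc | CC([H])=[C@@]=C([H])[Zn]CC | intermediate
13 | {5-[(3S,4R,6S,7S)-4-hydroxy-3,7,11-trimethyldodec-10-en-1-yn-6-yl]furan-3-yl}methyl acetate | CC(=O)OCc1coc(c1)[C@H]([C@@H](C)CCC=C(C)C)C[C@@H](O)[C@H](C#C)C | intermediate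
14 | {5-[(3S,4S,6S,7S)-4-acetoxy-3,7,11-trimethyldodec-10-en-1-yn-6-yl]furan-3-yl}methyl acetate | CC(=O)OCc1coc(c1)[C@H]([C@@H](C)CCC=C(C)C)C[C@H](OC(C)=O)[C@H](C#C)C | intermediate
15 | [(6S,8S,9S)-8-acetoxy-9-methyl-6-[(2S)-6-methylhept-5-en-2-yl]-6,7,8,9-tetrahydro-2-benzoxepin-4-yl]methyl acetate (oxepine tautomer of the 7,8-arene oxide of 16) | CC(=O)OCC1=COC=C2C(=C1)[C@H]([C@@H](C)CCC=C(C)C)C[C@H](OC(C)=O)[C@H]2C | intermediate
16 | [(5S,6S,8S)-6-acetoxy-4-hydroxy-5-methyl-8-[(2S)-6-methylhept-5-en-2-yl]-5,6,7,8-tetrahydronaphthalen-2-yl]methyl acetate, (1S,2S,4S,11S)-2,19-diacetoxyserrulat-14-en-8-ol | CC(=O)OCc1cc(O)c2c(c1)[C@H]([C@@H](C)CCC=C(C)C)C[C@H](OC(C)=O)[C@H]2C | target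

**Step count**
Total: 9 steps. Longest linear sequence: 6 steps (1, 2, 5, 7, 8, 9 from furan-3-ylmethanol; equally 3, 4, 5, 7, 8, 9 from (S)-citronellal).

**Three steps most likely to fail, with fallbacks**

Step 9 is the riskiest. It is a new substrate class for the furan–yne reaction, and it may suffer slow 6-exo attack, acetate-assisted alkyne hydration or arene oxide opening the wrong way. Changing to cationic Au(I) or PtCl2 is only a change of conditions. The fallback sets out from 14 and comes back at 16 without carbophilic catalysis. Dehydrogenative C(sp)–H borylation of 14 (HBpin, Ir or Cu catalyst, rt) gives the alkynyl pinacol boronate F1. Heating (mesitylene, 160 °C, BHT) effects the intramolecular furan Diels–Alder reaction to the 7-oxanorbornadiene boronate F2, and both bridgehead diastereomers serve. Fe2(CO)9 (benzene, 80 °C) removes the bridging oxygen and aromatises to the aryl boronate F3. NaBO3·4H2O (THF/H2O, rt) oxidises C–B to C–OH and gives 16. Boron now marks C8 for oxygen, so the regiochemistry no longer depends on an arene oxide; the thermal cycloaddition onto a weakly activated alkyne is itself demanding.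

Step 5 is second. The enal is γ-branched and slow, the furan is not electron-rich, the diastereoselectivity is a case of double stereodifferentiation, and a dienamine could epimerise C4 of 8. The fallback sets out from 3 (isolated after the borylation of step 2, before KHF2) and 8 and comes back directly at 9 (no new compound, F0). It is a rhodium-catalysed Hayashi–Miyaura 1,4-addition ([RhCl(C2H4)2]2, chiral bicyclic diene ligand, aq. K3PO4, dioxane, 30 °C). The furyl group is then delivered by a chiral aryl-rhodium species instead of through iminium activation, no secondary amine is present, and the ligand enantiomer is chosen for the 3S product.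

Step 8 is third. Mitsunobu inversion with a weak acid at a carbinol flanked by a propargylic methine may stall or give the enyne by elimination. The fallback sets out from 9 and comes back at 14 without any inversion. (2S)-But-3-yn-2-ol F4 (bought) is mesylated to (2S)-but-3-yn-2-yl methanesulfonate F5. Bu3SnLi/CuBr·SMe2 (anti-SN2') gives (M)-tributyl(buta-1,2-dien-1-yl)stannane F6. BF3·OEt2-promoted addition of F6 to 9 (CH2Cl2, −78 °C, open anti-SE2' transition state) gives the syn alcohol {5-[(3S,4S,6S,7S)-4-hydroxy-3,7,11-trimethyldodec-10-en-1-yn-6-yl]furan-3-yl}methyl acetate F7 directly. Ac2O/pyridine/DMAP then gives 14.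

**Further compounds**
F1 | step 9 | {5-[(3S,4S,6S,7S)-4-acetoxy-3,7,11-trimethyl-1-(4,4,5,5-tetramethyl-1,3,2-dioxaborolan-2-yl)dodec-10-en-1-yn-6-yl]furan-3-yl}methyl acetate | CC(=O)OCc1coc(c1)[C@H]([C@@H](C)CCC=C(C)C)C[C@H](OC(C)=O)[C@H](C#CB1OC(C)(C)C(C)(C)O1)C
F2 | step 9 | 7-oxanorbornadiene boronate from the intramolecular Diels–Alder reaction of F1 (bridgehead carbons as a mixture, side-chain centres as in 14) | CC(=O)OCC1=CC23OC1C(B4OC(C)(C)C(C)(C)O4)=C2[C@H](C)[C@@H](OC(C)=O)C[C@H]3[C@@H](C)CCC=C(C)C
F3 | step 9 | [(5S,6S,8S)-6-acetoxy-5-methyl-8-[(2S)-6-methylhept-5-en-2-yl]-4-(4,4,5,5-tetramethyl-1,3,2-dioxaborolan-2-yl)-5,6,7,8-tetrahydronaphthalen-2-yl]methyl acetate | CC(=O)OCc1cc(B3OC(C)(C)C(C)(C)O3)c2c(c1)[C@H]([C@@H](C)CCC=C(C)C)C[C@H](OC(C)=O)[C@H]2C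
F0 | step 5 | none | none
F4 | step 8 | (2S)-but-3-yn-2-ol (bought) | C[C@H](O)C#C
F5 | step 8 | (2S)-but-3-yn-2-yl methanesulfonate | C[C@H](OS(C)(=O)=O)C#C
F6 | step 8 | (M)-tributyl(buta-1,2-dien-1-yl)stannane | CC([H])=[C@]=C([H])[Sn](CCCC)(CCCC)CCCC
F7 | step 8 | {5-[(3S,4S,6S,7S)-4-hydroxy-3,7,11-trimethyldodec-10-en-1-yn-6-yl]furan-3-yl}methyl acetate | CC(=O)OCc1coc(c1)[C@H]([C@@H](C)CCC=C(C)C)C[C@H](O)[C@H](C#C)C
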